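Remark on the chemistry: (benzyloxymethyl)tributylstannane 12 is treated as a purchasable reagent; if it must be made, Bu3SnH is hydroxymethylated (LDA, paraformaldehyde) and benzylated (NaH, BnBr) beforehand.

## Analysis of the target

The target 23 is a lignan built on a single tetrahydrofuran ring (O1, C2 to C5). It carries a 4-hydroxy-3,5-dimethoxyphenyl group on each ether carbon (C2, C5) and a hydroxymethyl group on C3 and on C4, and it is C2-symmetric. All four ring carbons are stereocentres, (2R,3S,4S,5R): every vicinal pair is trans, so the aryl groups are 2,5-trans and the hydroxymethyl groups 3,4-trans. This all-trans array is the thermodynamically preferred one, so a centre that can be equilibrated late will fall into place, while any centre that cannot be equilibrated must be set correctly when it is made. The sensitive sites are the two ring C–O bonds, which are benzylic and para to a phenol: acid ionises them through a quinone methide, and forcing hydrogenolysis cleaves them. The electron-rich arenes and free phenols are also easily oxidised. The difficulty is to build four contiguous stereocentres on a five-membered ring as one enantiomer, with two bulky electron-rich aryl groups on the ether carbons, without passing through benzylic cations. The strategy rests on the C2–C3 bond, which joins an aryl-bearing ether carbon to a carbon carrying a one-carbon oxidised arm. A 1,2-shift in a six-membered α-diazo ketone creates exactly this bond: the acyl-bound, oxygen- and aryl-bearing carbon migrates to the diazo carbon, and the former carbonyl carbon becomes the C3 arm. The stereochemical problem is thereby moved onto a tetrahydropyran-3-one, where the substituents can be introduced one at a time.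

## Retrosynthetic reasoning

**23 from 22.** Only the three O–benzyl bonds are cut. Benzyl is the one protecting group that survives every reagent of the route, and all three can be removed together in the last step, so the free phenols never meet an oxidant or a base.

**22 from 21.** The C3 hydroxymethyl group is taken back to a methyl ester. The ester is what the ring contraction delivers, and it makes C3 epimerisable for as long as that is useful.

**21 from 18 (key disconnection).** The C2–C3 bond of the tetrahydrofuran is cut and C2 is reconnected to the ester carbon, which gives the six-membered 4-diazo-pyran-3-one 18.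
- This bond is chosen over a ring C–O bond or the C3–C4 bond because a ring contraction involves no cyclisation and no benzylic cation, and because the migrating carbon keeps its configuration.
- The gain is that three of the four stereocentres (C2, C4, C5 of 21) are already present in 18, in a ring where they can be set by pyranone chemistry.
- The forward reaction has to expel the diazo nitrogen atoms, shift C2 from the carbonyl carbon to the diazo carbon, and capture the resulting ketene 19 as the ester.

**18 from 15.** The C4–N bond is cut back to the silyl enol ether 15. The enol ether defines the enolate regiochemistry away from C2, which is benzylic and α to the ketone, and whose epimerisation would lead into the more stable 2,6-cis series.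

**15 from 11 and 12.** The C5–CH2 bond is cut: the benzyloxymethyl group from 12 is added to the enone 11 in a conjugate sense. The neighbouring C6 aryl group directs the attack to the opposite face, and the addition produces the enolate that the next step needs.

**11 from 8 and 10.** The C6–aryl bond is cut. Arylation of the cyclic enol ether 8 by the diazonium salt 10 puts the aryl group on the oxygen-bearing carbon, trans to the C2 aryl group, and regenerates the enone in the same operation.

**8 from 7 from 6.** The pyranone ring is traced back to a furan. Oxidative ring expansion of the furylcarbinol 6 gives the hemiacetal 7, and reductive removal of its C6 oxygen unveils the enol ether 8. The carbinol carbon of 6 becomes C2 of the target.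

**6 from 5 from 2 and 3.** The aryl–carbinol C–C bond is cut back to the aryl bromide 2 and the aldehyde 3. The racemic carbinol 5 is resolved to 6, which fixes the single stereocentre from which all others are derived.

**10 from 9 from 2, and 2 from 1.** Both aryl groups come from the same bromide 2 (the benzyl ether of phenol 1): once as a carbon nucleophile, once, after amination to 9, as the diazonium electrophile 10.

## Alternatives that were turned down

**Alternative 1:** Both arenes are disconnected instead of the heterocycle. In each aryl ring the bonds C2'–C3' and C5'–C6' are cut, which leaves a three-carbon vinamidinium unit on C2 and on C5 of the tetrahydrofuran (bis-salt A3) and two molecules of the symmetrical ketone A2. In the forward key step a strong alkoxide base would condense A3 twice with A2. Each ketone uses both α-carbons, the amine leaving groups are lost, and the bis(silyl) ether A1 appears with both phenols free.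
- For it: no aryl–carbon bond has to be made at a hindered ether carbon, no phenol protection is needed, and the twofold operation mirrors the C2 symmetry. The end-game is a fluoride desilylation, which is gentler toward the benzylic ring C–O bonds than the hydrogenolysis used here; on that point the alternative is stronger.
- Against it: A3 already holds all four ring stereocentres, so the stereochemical problem is only moved into a precursor no easier to reach than 21. In every neutral intermediate of the condensation the ring oxygen is allylic to an enamine, so vinylogous β-elimination can open the ring. A double (3+3) closure of a vinamidinium salt with a bis-α-alkoxy ketone to a 2,6-dialkoxyphenol has no close analogy, so the key step would be method development carried out twice on a dication.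
- Comparison: the chosen route is not shorter, but its ring-forming event has a regiochemistry that is fixed by structure, and every other step is of a known type on its substrate class.

**Alternative 2:** The C3–C4 bond and both ring C–O bonds are cut at once, back to two molecules of the sinapoyl imide A5, which carries an oxazolidinone auxiliary. In the forward key step a one-electron oxidant in wet solvent generates the phenoxyl radicals, and these couple through their β-carbons. The bis(quinone methide) is hydrated, and the new benzylic hydroxyl adds to the second quinone methide to close the ring, giving A4. Hydride reduction of both imides would then give 23.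
- For it: it is by far the shortest route and is clearly stronger in step economy. It uses the C2 symmetry, and reversible quinone methide chemistry should place the aryl groups trans to their neighbours.
- Against it: three selectivities must be met in one step. The bis(quinone methide) can close by intramolecular arylation to an aryldihydronaphthalene instead of being hydrated. The chiral versus meso pairing at the new C3–C4 bond must be controlled. Above all, the absolute sense must be dictated by auxiliaries that sit three atoms away from the coupling carbons of a planar, delocalised radical, which is a weak lever.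
- Comparison: the chosen route gives up the brevity but sets each stereocentre by its own control element (resolution, carbopalladation anti to an aryl group, anti conjugate addition, thermodynamic equilibration), so a failure stays local.

**Alternative 3:** Both aryl–carbon bonds (C2–aryl and C5–aryl) are cut, back to the bis-acetal A8 and two molecules of the phenol A7. In the forward key step a boron Lewis acid ionises each acetal carbon in turn to an oxocarbenium ion, which A7 attacks through the carbon para to its hydroxyl group. The product is the diacetate A6, and mild methanolysis of the acetates would finish the synthesis.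
- For it: it is highly convergent, the para selectivity is inherent in A7, and no phenol protection is needed. The new centres should form trans to the neighbouring acetoxymethyl groups, also under thermodynamic control. On convergence and cost of the aryl source it is stronger than the chosen route.
- Against it: the product ethers, para to a free hydroxyl, ionise more easily than the starting acetal, and excess A7 can then add again with ring opening to diarylmethanes. O-attack of the phenol and participation of the acetate carbonyl at the oxocarbenium ion compete. The enantiopure core A8 still needs its own asymmetric synthesis.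
- Comparison: the chosen route never exposes an electron-rich benzylic ether carbon to acid. Both aryl–carbon bonds are made by organometallic steps, and the ring is finished under light and mild base.

Key step: step 11

## Route

Step 1
Reactants: 1 4-bromo-2,6-dimethoxyphenol
Product: 2 2-(benzyloxy)-5-bromo-1,3-dimethoxybenzene
Conditions: BnBr, K2CO3, DMF, 60 °C
Reagents that add atoms: benzyl bromide, BrCc1ccccc1
Why: Williamson etherification of the phenoxide. Benzyl is chosen because it should survive organolithium, peracid, Zn/AcOH, Pd, cuprate, amine base, light above 300 nm and hydride, and all three benzyl groups can leave together at the end.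

Step 2
Reactants: 2 2-(benzyloxy)-5-bromo-1,3-dimethoxybenzene; 3 furfural
Product: 5 rac-[4-(benzyloxy)-3,5-dimethoxyphenyl](furan-2-yl)methanol, via aryllithium 4 (not isolated)
Conditions: n-BuLi, THF, −78 °C; then 3, −78 → 0 °C; aq. NH4Cl
Reagents that add atoms: none
Why: Bromine–lithium exchange is fast at −78 °C for this bromide, which has no substituent ortho to bromine, and the aryllithium adds 1,2 to the aldehyde. The carbinol centre is formed racemic and is resolved in step 3.

Step 3
Reactants: 5 rac-[4-(benzyloxy)-3,5-dimethoxyphenyl](furan-2-yl)methanol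
Product: 6 (S)-[4-(benzyloxy)-3,5-dimethoxyphenyl](furan-2-yl)methanol
Conditions: Ti(OiPr)4 (0.2 equiv), D-(−)-diisopropyl tartrate (0.24 equiv), t-BuOOH (0.6 equiv), 4 Å MS, CH2Cl2, −20 °C, run to about 55–60 % conversion
Reagents that add atoms: none
Why: Sharpless kinetic resolution of a 2-furylcarbinol: the titanium tartrate peroxide complex oxidises the furan of the matched enantiomer to a pyranone much faster than that of the mismatched one. By the usual mnemonic (furan as the alkene, aryl as the carbinol substituent) the D-(−)-tartrate should consume the (R)-alcohol and leave (S)-6 in high enantiomeric purity past half conversion. This carbon becomes C2 of the target.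

Step 4
Reactants: 6 (S)-[4-(benzyloxy)-3,5-dimethoxyphenyl](furan-2-yl)methanol
Product: 7 (2S)-2-[4-(benzyloxy)-3,5-dimethoxyphenyl]-6-hydroxy-2H-pyran-3(6H)-one (mixture of C6 anomers)
Conditions: mCPBA, CH2Cl2, 0 °C
Reagents that add atoms: 3-chloroperbenzoic acid, O=C(OO)c1cccc(Cl)c1
Why: Achmatowicz rearrangement: peracid oxidation of the furan gives the ring-opened ene-dione, which the carbinol oxygen closes to the 6-hydroxypyranone. The stereocentre is not involved, and the furan is far more reactive toward the peracid than the trialkoxyarene.

Step 5
Reactants: 7 (2S)-2-[4-(benzyloxy)-3,5-dimethoxyphenyl]-6-hydroxy-2H-pyran-3(6H)-one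
Product: 8 (2S)-2-[4-(benzyloxy)-3,5-dimethoxyphenyl]-2H-pyran-3(4H)-one (C4 methylene, C5=C6 enol ether)
Conditions: Zn dust, AcOH, rt
Reagents that add atoms: none
Why: Reductive γ-deoxygenation of an Achmatowicz product: two-electron reduction of the enone expels the vinylogous C6 oxygen, and kinetic protonation of the zinc dienolate at C4 leaves the C5=C6 enol ether. The medium is weakly acidic and free of amine base, so C2, which is benzylic and α to the ketone, should keep its configuration.

Step 6
Reactants: 2 2-(benzyloxy)-5-bromo-1,3-dimethoxybenzene
Product: 9 4-(benzyloxy)-3,5-dimethoxyaniline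
Conditions: Pd2(dba)3 (1 mol %), P(t-Bu)3 (2 mol %), LiN(SiMe3)2, toluene, rt → 50 °C; then 1 M HCl; aq. NaOH
Reagents that add atoms: lithium bis(trimethylsilyl)amide, [Li]N([Si](C)(C)C)[Si](C)(C)C
Why: Buchwald–Hartwig amination with LiN(SiMe3)2 as an ammonia equivalent. The bromine has no ortho substituent, which allows coupling of the bulky silylamide, and acid hydrolysis of the N–Si bonds frees the primary aniline.

Step 7
Reactants: 9 4-(benzyloxy)-3,5-dimethoxyaniline
Product: 10 4-(benzyloxy)-3,5-dimethoxybenzenediazonium tetrafluoroborate
Conditions: NaNO2, 48 % aq. HBF4, EtOH/H2O, 0 °C; precipitation with Et2O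
Reagents that add atoms: sodium nitrite, [Na+].[O-]N=O; tetrafluoroboric acid, [H+].F[B-](F)(F)F
Why: Diazotisation of the aniline. The arenediazonium ion is stabilised by the para oxygen and should be isolable as its tetrafluoroborate by precipitation.

Step 8
Reactants: 8 (2S)-2-[4-(benzyloxy)-3,5-dimethoxyphenyl]-2H-pyran-3(4H)-one; 10 4-(benzyloxy)-3,5-dimethoxybenzenediazonium tetrafluoroborate
Product: 11 (2S,6R)-2,6-bis[4-(benzyloxy)-3,5-dimethoxyphenyl]-2H-pyran-3(6H)-one (2,6-trans)
Conditions: Pd(OAc)2 (5 mol %), NaOAc (2 equiv), MeCN, rt
Reagents that add atoms: none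
Why: Heck–Matsuda arylation of a cyclic enol ether: Pd(OAc)2 is reduced in the flask to zerovalent palladium, which inserts into the C–N bond of 10. The cationic arylpalladium adds across C5=C6 with the aryl group on the oxygen-bearing C6 and on the face away from the C2 aryl group, which sets C6 as R. syn-β-Hydride elimination can only use a C4 hydrogen (the C6 hydrogen is anti to palladium) and so gives the conjugated enone, at room temperature and without amine base.

Step 9
Reactants: 11 (2S,6R)-2,6-bis[4-(benzyloxy)-3,5-dimethoxyphenyl]-2H-pyran-3(6H)-one; 12 (benzyloxymethyl)tributylstannane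
Product: 15 (2S,5S,6R)-2,6-bis[4-(benzyloxy)-3,5-dimethoxyphenyl]-5-(benzyloxymethyl)-3-(trimethylsilyloxy)-5,6-dihydro-2H-pyran, via benzyloxymethyllithium 13 (not isolated), via lithium bis(benzyloxymethyl)cuprate 14 (not isolated)
Conditions: 12 (3 equiv), n-BuLi, THF, −78 °C; CuBr·SMe2 (1.5 equiv), −78 → −40 °C; then Me3SiCl, 11, −78 °C; Et3N, pentane, cold aq. NaHCO3
Reagents that add atoms: chlorotrimethylsilane, C[Si](C)(C)Cl
Why: Conjugate addition of an α-alkoxymethyl cuprate (BnOCH2)2CuLi, made by tin–lithium exchange and transmetallation to copper and accelerated by Me3SiCl. The reagent should attack C5 anti to the adjacent C6 aryl group, as in 4-substituted cyclohexenones, which sets C5 as S (5,6-trans). O-Silylation fixes the enolate as the C3=C4 silyl enol ether, so C2 is never enolised.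

Step 10
Reactants: 15 (2S,5S,6R)-2,6-bis[4-(benzyloxy)-3,5-dimethoxyphenyl]-5-(benzyloxymethyl)-3-(trimethylsilyloxy)-5,6-dihydro-2H-pyran
Product: 18 (2S,5S,6R)-2,6-bis[4-(benzyloxy)-3,5-dimethoxyphenyl]-5-(benzyloxymethyl)-4-diazotetrahydro-2H-pyran-3-one, via lithium enolate 16 (not isolated), via trifluoroacetyl ketone 17 (not isolated)
Conditions: MeLi, THF, 0 °C; CF3CO2CH2CF3, −78 °C; dil. HCl wash; then MsN3, Et3N, H2O (1 equiv), MeCN, rt
Reagents that add atoms: methanesulfonyl azide, CS(=O)(=O)N=[N+]=[N-]
Why: MeLi cleaves the Si–O bond and releases the regiodefined lithium enolate, which is C-acylated by CF3CO2CH2CF3. Detrifluoroacetylative (Regitz-type) diazo transfer from MsN3 to the resulting 1,3-dicarbonyl compound then installs the diazo group at C4 under Et3N, a base that should be too weak to deprotonate C2 at a useful rate. C4 is the only position that can take the diazo group, because C2 is a methine.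

Step 11
Reactants: 18 (2S,5S,6R)-2,6-bis[4-(benzyloxy)-3,5-dimethoxyphenyl]-5-(benzyloxymethyl)-4-diazotetrahydro-2H-pyran-3-one
Product: 21 methyl (2R,3R,4S,5R)-2,5-bis[4-(benzyloxy)-3,5-dimethoxyphenyl]-4-(benzyloxymethyl)tetrahydrofuran-3-carboxylate (all-trans), via ketene 19 (not isolated), via cis ester 20 (not isolated)
Conditions: hν (medium-pressure Hg lamp, Pyrex, λ > 300 nm), MeOH/THF 4:1, 0 °C; then NaOMe (0.3 equiv), MeOH, rt
Reagents that add atoms: methanol, CO
Why: Excitation of the diazo ketone, which the ring holds in the s-cis geometry, expels N2 in concert with the 1,2-shift of C2 from the carbonyl carbon C3 to the diazo carbon C4, so the free-carbene channels (O–H insertion, 1,2-hydride shift) are largely bypassed; the ketene 19, exocyclic to the new tetrahydrofuran, is captured by methanol. The closest known reaction type is the photochemical Wolff ring contraction of 2-diazocycloalkanones and their oxygen-heterocyclic analogues to the next smaller ring carboxylate. The five-membered ring arises by a 1,2-shift within an existing ring, not by an end-to-end cyclisation, so no exo or endo closure mode has to be met. C2 migrates with retention and keeps the configuration fixed in step 3, and the old C5 and C6 (C4 and C5 of the new ring) are not touched. The one new stereocentre, C3, forms when the ketene-derived ester enol is protonated, kinetically from the face away from the C2 aryl and C4 benzyloxymethyl groups, which should give mainly the cis ester 20. NaOMe then equilibrates this centre through the ester enolate to 21, trans to both neighbours and the only arrangement without two cis-vicinal contacts. The regiochemistry needs no control, since only C4 carries the diazo group and only C2 can migrate. The selectivity the step does need, rearrangement over carbene trapping by the solvent, rests on the locked s-cis geometry, and the Pyrex cut-off keeps the benzyl ethers and trialkoxyarenes out of the excitation window.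

Step 12
Reactants: 21 methyl (2R,3R,4S,5R)-2,5-bis[4-(benzyloxy)-3,5-dimethoxyphenyl]-4-(benzyloxymethyl)tetrahydrofuran-3-carboxylate
Product: 22 [(2R,3S,4S,5R)-2,5-bis[4-(benzyloxy)-3,5-dimethoxyphenyl]-4-(benzyloxymethyl)tetrahydrofuran-3-yl]methanol
Conditions: LiAlH4, THF, 0 °C
Reagents that add atoms: none
Why: Hydride reduction of the ester to the primary alcohol. Benzyl ethers and the tetrahydrofuran are inert, and C3 can no longer epimerise once the carbonyl is gone.

Step 13
Reactants: 22 [(2R,3S,4S,5R)-2,5-bis[4-(benzyloxy)-3,5-dimethoxyphenyl]-4-(benzyloxymethyl)tetrahydrofuran-3-yl]methanol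
Product: 23 [(2R,3S,4S,5R)-2,5-bis(4-hydroxy-3,5-dimethoxyphenyl)tetrahydrofuran-3,4-diyl]dimethanol
Conditions: H2 (1 atm), Pd/C (10 %), EtOAc/EtOH, rt, stopped when the last benzyl ether is consumed
Reagents that add atoms: none
Why: Hydrogenolysis of two aryl benzyl ethers and one primary alkyl benzyl ether. These should cleave faster than the ring C–O bonds, which are secondary, flanked by substituents and part of a dialkyl ether. The neutral solvent avoids acid-promoted ionisation of the 4-hydroxybenzylic ether carbons.

## Compound list

1 | 4-bromo-2,6-dimethoxyphenol | COc1cc(Br)cc(OC)c1O | starting material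
2 | 2-(benzyloxy)-5-bromo-1,3-dimethoxybenzene | COc1cc(Br)cc(OC)c1OCc1ccccc1 | intermediate
3 | furfural (furan-2-carbaldehyde) | O=Cc1ccco1 | starting material
4 | [4-(benzyloxy)-3,5-dimethoxyphenyl]lithium | [Li]c1cc(OC)c(OCc2ccccc2)c(OC)c1 | intermediate
5 | rac-[4-(benzyloxy)-3,5-dimethoxyphenyl](furan-2-yl)methanol | COc1cc(C(O)c2ccco2)cc(OC)c1OCc1ccccc1 | intermediate
6 | (S)-[4-(benzyloxy)-3,5-dimethoxyphenyl](furan-2-yl)methanol | COc1cc([C@@H](c2ccco2)O)cc(OC)c1OCc1ccccc1 | intermediate
7 | (2S)-2-[4-(benzyloxy)-3,5-dimethoxyphenyl]-6-hydroxy-2H-pyran-3(6H)-one, C6 anomers | COc1cc([C@@H]2OC(O)C=CC2=O)cc(OC)c1OCc1ccccc1 | intermediate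
8 | (2S)-2-[4-(benzyloxy)-3,5-dimethoxyphenyl]-2H-pyran-3(4H)-one | COc1cc([C@@H]2OC=CCC2=O)cc(OC)c1OCc1ccccc1 | intermediate
9 | 4-(benzyloxy)-3,5-dimethoxyaniline | COc1cc(N)cc(OC)c1OCc1ccccc1 | intermediate
10 | 4-(benzyloxy)-3,5-dimethoxybenzenediazonium tetrafluoroborate | COc1cc([N+]#N)cc(OC)c1OCc1ccccc1.F[B-](F)(F)F | intermediate
11 | (2S,6R)-2,6-bis[4-(benzyloxy)-3,5-dimethoxyphenyl]-2H-pyran-3(6H)-one | COc1cc([C@@H]2O[C@@H](c3cc(OC)c(OCc4ccccc4)c(OC)c3)C=CC2=O)cc(OC)c1OCc1ccccc1 | intermediate
12 | (benzyloxymethyl)tributylstannane | CCCC[Sn](CCCC)(CCCC)COCc1ccccc1 | starting material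
13 | (benzyloxymethyl)lithium | [Li]COCc1ccccc1 | intermediate
14 | lithium bis(benzyloxymethyl)cuprate | [Li+].[Cu-](COCc1ccccc1)COCc1ccccc1 | intermediate
15 | (2S,5S,6R)-2,6-bis[4-(benzyloxy)-3,5-dimethoxyphenyl]-5-(benzyloxymethyl)-3-(trimethylsilyloxy)-5,6-dihydro-2H-pyran | COc1cc([C@@H]2O[C@@H](c3cc(OC)c(OCc4ccccc4)c(OC)c3)[C@H](COCc3ccccc3)C=C2O[Si](C)(C)C)cc(OC)c1OCc1ccccc1 | intermediate
16 | lithium enolate of the 3-ketone (C3–O–Li, C3=C4), stereocentres as in 15 | COc1cc([C@@H]2O[C@@H](c3cc(OC)c(OCc4ccccc4)c(OC)c3)[C@H](COCc3ccccc3)C=C2O[Li])cc(OC)c1OCc1ccccc1 | intermediate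
17 | (2S,5S,6R)-2,6-bis[4-(benzyloxy)-3,5-dimethoxyphenyl]-5-(benzyloxymethyl)-4-(trifluoroacetyl)tetrahydro-2H-pyran-3-one (C4 epimers and enol) | COc1cc([C@@H]2O[C@@H](c3cc(OC)c(OCc4ccccc4)c(OC)c3)[C@H](COCc3ccccc3)C(C(=O)C(F)(F)F)C2=O)cc(OC)c1OCc1ccccc1 | intermediate
18 | (2S,5S,6R)-2,6-bis[4-(benzyloxy)-3,5-dimethoxyphenyl]-5-(benzyloxymethyl)-4-diazotetrahydro-2H-pyran-3-one | COc1cc([C@@H]2O[C@@H](c3cc(OC)c(OCc4ccccc4)c(OC)c3)[C@H](COCc3ccccc3)C(=[N+]=[N-])C2=O)cc(OC)c1OCc1ccccc1 | intermediate
19 | ketene exocyclic at C3 of the 2,5-diaryl-4-(benzyloxymethyl)tetrahydrofuran, other centres as in 21 | COc1cc([C@@H]2O[C@@H](c3cc(OC)c(OCc4ccccc4)c(OC)c3)[C@H](COCc3ccccc3)C2=C=O)cc(OC)c1OCc1ccccc1 | intermediate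
20 | methyl (2R,3S,4S,5R)-2,5-bis[4-(benzyloxy)-3,5-dimethoxyphenyl]-4-(benzyloxymethyl)tetrahydrofuran-3-carboxylate (ester cis to both neighbours) | COc1cc([C@@H]2O[C@@H](c3cc(OC)c(OCc4ccccc4)c(OC)c3)[C@H](COCc3ccccc3)[C@@H]2C(=O)OC)cc(OC)c1OCc1ccccc1 | intermediate
21 | methyl (2R,3R,4S,5R)-2,5-bis[4-(benzyloxy)-3,5-dimethoxyphenyl]-4-(benzyloxymethyl)tetrahydrofuran-3-carboxylate (all-trans) | COc1cc([C@@H]2O[C@@H](c3cc(OC)c(OCc4ccccc4)c(OC)c3)[C@H](COCc3ccccc3)[C@H]2C(=O)OC)cc(OC)c1OCc1ccccc1 | intermediate
22 | [(2R,3S,4S,5R)-2,5-bis[4-(benzyloxy)-3,5-dimethoxyphenyl]-4-(benzyloxymethyl)tetrahydrofuran-3-yl]methanol | COc1cc([C@@H]2O[C@@H](c3cc(OC)c(OCc4ccccc4)c(OC)c3)[C@H](COCc3ccccc3)[C@H]2CO)cc(OC)c1OCc1ccccc1 | intermediate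
23 | [(2R,3S,4S,5R)-2,5-bis(4-hydroxy-3,5-dimethoxyphenyl)tetrahydrofuran-3,4-diyl]dimethanol | COc1cc([C@@H]2O[C@@H](c3cc(OC)c(O)c(OC)c3)[C@H](CO)[C@H]2CO)cc(OC)c1O | target

## Step count and least certain steps

Total step count: 13. Longest linear sequence: 11 steps (1, 2, 3, 4, 5, 8, 9, 10, 11, 12, 13); steps 6 and 7 form a two-step branch from 2.

**Step 11 (key step).**
- Most likely to go wrong: diversion of the excited diazo ketone into carbene chemistry (insertion into the O–H bond of the solvent, 1,2-hydride shift from C5), or photochemical degradation of the electron-rich aryl ethers. During the equilibration, reversible β-elimination of the ring alkoxide from the ester enolate could erode material.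
- Fallback, from 15 back to 21, avoiding both the diazo ketone and light: cycloaddition of 4-nitrobenzenesulfonyl azide to the silyl enol ether (MeCN, rt → 50 °C) gives a triazoline. It loses N2 with the same C2-to-C4 shift and delivers, after aqueous work-up, the ring-contracted 2,5-bis[4-(benzyloxy)-3,5-dimethoxyphenyl]-4-(benzyloxymethyl)-N-(4-nitrophenylsulfonyl)tetrahydrofuran-3-carboxamide F1. N-Methylation with Me3SiCHN2 in MeOH/toluene gives the N-methyl-N-sulfonyl amide F2, which NaOMe in MeOH cleaves to the methyl ester while equilibrating C3, rejoining the route at 21.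

**Step 8.**
- Most likely to go wrong: incomplete facial discrimination in the carbopalladation, migration of the enol ether double bond into conjugation before coupling, or erosion of C2 by enolisation, because the C2 hydrogen is benzylic and α to the ketone.
- Fallback, from 7 back to 11, bypassing steps 5 to 8: BF3·OEt2 with 2,6-dimethoxyphenol in CH2Cl2 at −40 °C ionises the hemiacetal to the C6 oxocarbenium ion. The phenol attacks through its para carbon anti to the C2 aryl group (Friedel–Crafts C-arylation) and gives (2S,6R)-2-[4-(benzyloxy)-3,5-dimethoxyphenyl]-6-(4-hydroxy-3,5-dimethoxyphenyl)-2H-pyran-3(6H)-one F3. Mitsunobu benzylation (BnOH, PPh3, diisopropyl azodicarboxylate, THF) under neutral conditions then gives 11.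

**Step 9.**
- Most likely to go wrong: thermal decomposition of the α-alkoxy organocopper reagent before it adds, competing 1,2-addition, hydrolysis of the silyl enol ether on isolation, or incomplete anti selectivity if the remote C2 aryl group interferes.
- Fallback, from 11 back to 16: photoredox Giese addition of the benzyloxymethyl radical from potassium (benzyloxymethyl)trifluoroborate (Ir[dF(CF3)ppy]2(bpy)PF6, blue LEDs, acetone/MeOH), again anti to the C6 aryl group, gives (2S,5S,6R)-2,6-bis[4-(benzyloxy)-3,5-dimethoxyphenyl]-5-(benzyloxymethyl)tetrahydro-2H-pyran-3-one F4. Kinetic deprotonation at the less hindered C4 methylene with LiN(SiMe3)2 (THF, −78 °C) rejoins the route at the lithium enolate 16, which continues through step 10.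

**Step 10.**
- Most likely to go wrong: epimerisation at C2 by the amine base into the more stable 2,6-cis series, or O- instead of C-trifluoroacetylation of the hindered enolate.
- Fallback, from 15 back to 18: nitrosation of the silyl enol ether with NOCl (CH2Cl2, −20 °C) gives (2S,5S,6R)-2,6-bis[4-(benzyloxy)-3,5-dimethoxyphenyl]-5-(benzyloxymethyl)-4-(hydroxyimino)tetrahydro-2H-pyran-3-one F5. A Forster reaction with NH2Cl (from aq. NH3 and NaOCl, 0 °C, short contact) converts the oxime into the diazo ketone 18.

**Step 13.**
- Most likely to go wrong: over-reduction, that is hydrogenolytic cleavage of the ring C2–O1 or C5–O1 benzylic bonds, which become more labile once the para phenols are free. The primary alkyl benzyl ether is the slowest of the three to leave and prolongs the exposure.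
- Fallback, from 22 directly to 23 with no new intermediate: Lewis-acid debenzylation with BCl3 and pentamethylbenzene as a non-basic cation scavenger (CH2Cl2, −78 °C, MeOH quench), which removes aryl and alkyl benzyl ethers at low temperature without hydrogen.

## Further compounds

F1 | step 11 | (2R,4S,5R)-2,5-bis[4-(benzyloxy)-3,5-dimethoxyphenyl]-4-(benzyloxymethyl)-N-(4-nitrophenylsulfonyl)tetrahydrofuran-3-carboxamide (C3 as formed) | COc1cc([C@@H]2O[C@@H](c3cc(OC)c(OCc4ccccc4)c(OC)c3)[C@H](COCc3ccccc3)C2C(=O)NS(=O)(=O)c2ccc(cc2)[N+](=O)[O-])cc(OC)c1OCc1ccccc1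
F2 | step 11 | (2R,4S,5R)-2,5-bis[4-(benzyloxy)-3,5-dimethoxyphenyl]-4-(benzyloxymethyl)-N-methyl-N-(4-nitrophenylsulfonyl)tetrahydrofuran-3-carboxamide (C3 as formed) | COc1cc([C@@H]2O[C@@H](c3cc(OC)c(OCc4ccccc4)c(OC)c3)[C@H](COCc3ccccc3)C2C(=O)N(C)S(=O)(=O)c2ccc(cc2)[N+](=O)[O-])cc(OC)c1OCc1ccccc1
F3 | step 8 | (2S,6R)-2-[4-(benzyloxy)-3,5-dimethoxyphenyl]-6-(4-hydroxy-3,5-dimethoxyphenyl)-2H-pyran-3(6H)-one | COc1cc([C@@H]2O[C@@H](c3cc(OC)c(O)c(OC)c3)C=CC2=O)cc(OC)c1OCc1ccccc1
F4 | step 9 | (2S,5S,6R)-2,6-bis[4-(benzyloxy)-3,5-dimethoxyphenyl]-5-(benzyloxymethyl)tetrahydro-2H-pyran-3-one | COc1cc([C@@H]2O[C@@H](c3cc(OC)c(OCc4ccccc4)c(OC)c3)[C@H](COCc3ccccc3)CC2=O)cc(OC)c1OCc1ccccc1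
F5 | step 10 | (2S,5S,6R)-2,6-bis[4-(benzyloxy)-3,5-dimethoxyphenyl]-5-(benzyloxymethyl)-4-(hydroxyimino)tetrahydro-2H-pyran-3-one | COc1cc([C@@H]2O[C@@H](c3cc(OC)c(OCc4ccccc4)c(OC)c3)[C@H](COCc3ccccc3)C(=NO)C2=O)cc(OC)c1OCc1ccccc1
F0 | step 13 | none | none
A1 | alternative 1 | bis(triisopropylsilyl) ether of the target | COc1cc([C@@H]2O[C@@H](c3cc(OC)c(O)c(OC)c3)[C@H](CO[Si](C(C)C)(C(C)C)C(C)C)[C@H]2CO[Si](C(C)C)(C(C)C)C(C)C)cc(OC)c1O
A2 | alternative 1 | 1,3-dimethoxypropan-2-one | COCC(=O)COC
A3 | alternative 1 | all-trans 3,4-bis(triisopropylsilyloxymethyl)tetrahydrofuran-2,5-diyl bis[1,3-bis(dimethylamino)trimethinium] bis(hexafluorophosphate) | CN(C)C=C(C=[N+](C)C)[C@@H]1O[C@@H](C(C=[N+](C)C)=CN(C)C)[C@H](CO[Si](C(C)C)(C(C)C)C(C)C)[C@H]1CO[Si](C(C)C)(C(C)C)C(C)C.F[P-](F)(F)(F)(F)F.F[P-](F)(F)(F)(F)F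
A4 | alternative 2 | all-trans 2,5-bis(4-hydroxy-3,5-dimethoxyphenyl)tetrahydrofuran-3,4-dicarbonyl bis[(S)-4-benzyloxazolidin-2-one] | COc1cc([C@@H]2O[C@@H](c3cc(OC)c(O)c(OC)c3)[C@H](C(=O)N3[C@@H](Cc4ccccc4)COC3=O)[C@H]2C(=O)N2[C@@H](Cc3ccccc3)COC2=O)cc(OC)c1O
A5 | alternative 2 | (S)-4-benzyl-3-[(E)-3-(4-hydroxy-3,5-dimethoxyphenyl)prop-2-enoyl]oxazolidin-2-one | COc1cc(/C=C/C(=O)N2[C@@H](Cc3ccccc3)COC2=O)cc(OC)c1O
A6 | alternative 3 | diacetate of the target | COc1cc([C@@H]2O[C@@H](c3cc(OC)c(O)c(OC)c3)[C@H](COC(C)=O)[C@H]2COC(C)=O)cc(OC)c1O
A7 | alternative 3 | 2,6-dimethoxyphenol | COc1cccc(OC)c1O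
A8 | alternative 3 | [(3S,4S)-2,5-dimethoxytetrahydrofuran-3,4-diyl]bis(methylene) diacetate (acetal anomers) | COC1OC(OC)[C@H](COC(C)=O)[C@H]1COC(C)=O
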